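The runs are calculated on assumed constants; scatter was added.

The small charge of buffer base in this flask, 0.0500 M, is half of the electrophile's, and two chemists disagree over whether that matters.

| setting | red | amber | ochre | flask |
|---|---|---|---|---|
| electrophile | 0.10 M | 0.10 M | 0.10 M | 0.10 M |
| nucleophile | 0.090 M | 0.36 M | 0.18 M | 0.180 M |
| buffer base | 0.050 M | 0.050 M | 0.10 M | 0.0500 M |
| buffer acid | 0.010 M | 0.010 M | 0.010 M | 0.0100 M |
| remark | run made earlier | run made earlier | run made earlier |  |
| time |  |  |  | 10 min |

- red (time / min: electrophile / %, target / %): 0.667: 92.3, 9.4; 2.00: 80.6, 18.8; 4.00: 68.2, 25.6; 6.00: 61.3, 28.0; 8.00: 56.1, 29.3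
- amber (time / min: electrophile / %, target / %): 1.50: 51.1, 41.7; 3.00: 29.5, 46.5; 5.00: 16.1, 38.1; 6.00: 13.2, 35.2; 8.00: 6.8, 29.1
- ochre (time / min: electrophile / %, target / %): 1.50: 71.3, 25.8; 3.00: 54.1, 36.8; 5.00: 39.6, 38.5; 6.00: 35.0, 37.5; 8.00: 29.4, 34.4

(each reading ± 1 percentage point)

- part of the electrophile that has reacted at 10 min
- pH of the solution at 10 min

- acid is the free proton; pH is minus the decimal logarithm of its molar concentration
- steps thought possible: electrophile + nucleophile -> acid + target + leaving group; protonated nucleophile <-> nucleophile + acid; buffer acid <-> buffer base + acid; nucleophile <-> dormant form; nucleophile + target -> over-reaction product; target + leaving group -> side product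
- the earlier runs do not show the pH; that part of a forecast is a guess

The first chemist sees plain second-order kinetics, with the electrophile as limiting reagent. From the first ochre reading she takes k = 1.37 /M/min, so she expects 81.8% reacted at 10 min.

The second chemist divides the rate of nucleophile loss by the rate of electrophile loss, so that time drops out. Counting just the first step and the uptake of acid, she puts the ratio at one while buffer base takes up the released acid, and at two once acid falls on the nucleophile. On that count, full reaction needs 2 c(electrophile) − c(buffer base) of nucleophile. She calls c(nucleophile) over that demand the nucleophile cover: 1.20 here, against 0.600 in the red run and 2.40 in the amber run.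

The cover gives no percentage, so she stands on the forecast: 72% reacted (66% to 78%) and pH 7 (5 to 9). Its ground is “once the buffer is spent, it protonates the nucleophile”.

The flask gives 73.7% reacted and pH 7.71, so the forecast holds and the plain figure stands too high.

    electrophile + nucleophile → acid + target + leaving group (k = 0.0249 /M/s)
    protonated nucleophile ⇌ nucleophile + acid, settled at all times (K = 4.00 × 10⁻⁸ M)
    buffer acid ⇌ buffer base + acid, settled at all times (K = 4.00 × 10⁻¹⁰ M)
    nucleophile ⇌ dormant form (K = 0.275, k = 0.00153 /s)
    nucleophile + target → over-reaction product (k = 0.00809 /M/s)
    target + leaving group → side product (k = 0.0354 /M/s)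

At 10.0 min the flask keeps 2.39% of its charge of buffer base, and the cover reckoned on the free nucleophile, electrophile and buffer base then standing is 0.988. The plain view stays near the amber run, where it reckons 27.4% electrophile left at 3.00 min against 29.5% read.

A neighbouring flask charged with 0.013 M of buffer base, all else as in the flask, has a cover of 0.963, lower than the flask's. That neighbour has 66.9% reacted at 10 min, less than the flask, and then holds 0.0540 M of protonated nucleophile.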